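**Retrosynthetic overview**
- Target ⇒ cut the methylene bridge (C–C on both sides of CH2): a dearomatised (R)-acetyl(methyl)(prenyl)cyclohexadienone half, a 3-prenylphloroacetophenone half, and formaldehyde.
- (R)-half ⇒ its quaternary C–prenyl bond is traced back to a C–O bond: the 4-O-(1,1-dimethylallyl) ether of 3-methylphloroacetophenone. A chiral Pd catalyst relays the prenyl unit O→C and sets the only stereocentre.
- Ether ⇒ C–O disconnection (key bond): 3-methylphloroacetophenone + a tert-prenyl carbonate, by Pd-catalysed allylic etherification of the para-OH.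
- Aromatic half ⇒ phloroacetophenone + prenyl bromide (direct C-prenylation).
- Ring order: no ring is built. Both six-membered rings are bought as phloroglucinol nuclei; the methyl-bearing one is dearomatised (step 3) before the two are joined (step 4).

Assumption: the target is read as the (R)-enantiomer in the tautomer drawn (the descriptor depends on the tautomer, the spatial arrangement does not); 3-methylphloroacetophenone and tert-butyl 2-methylbut-3-en-2-yl carbonate are taken as catalogue items.

**Route**

Step 1
Reactants: 1 1-(2,4,6-trihydroxyphenyl)ethan-1-one (phloroacetophenone); 2 1-bromo-3-methylbut-2-ene (prenyl bromide)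
Product: 3 1-[2,4,6-trihydroxy-3-(3-methylbut-2-en-1-yl)phenyl]ethan-1-one
Conditions: 2 (1.0 equiv), KOH (1.0 equiv, 5% aq.), 0 °C → rt, 3 h
Reagents that add atoms: prenyl bromide (2), CC(C)=CCBr
Why: Friedel–Crafts-type C-alkylation of the ambident phloroglucinolate in water (protic medium favours C- over O-alkylation); the two free ring carbons are equivalent, so only mono- versus di-prenylation must be held by stoichiometry, and no stereocentre is formed.

Step 2
Reactants: 4 1-(2,4,6-trihydroxy-3-methylphenyl)ethan-1-one (3-methylphloroacetophenone); 5 tert-butyl 2-methylbut-3-en-2-yl carbonate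
Product: 6 1-{2,6-dihydroxy-3-methyl-4-[(2-methylbut-3-en-2-yl)oxy]phenyl}ethan-1-one
Conditions: 5 (1.1 equiv), Pd(PPh3)4 (5 mol%), THF, 0 °C, 30 min; NaHCO3 wash
Reagents that add atoms: tert-butyl 2-methylbut-3-en-2-yl carbonate (5), CC(C)(C)OC(=O)OC(C)(C)C=C
Why: Tsuji–Trost allylic etherification under kinetic control, in which the most acidic, non-chelated 4-OH (para to the acetyl) attacks the more substituted terminus of the π-prenyl–Pd complex to give the tertiary aryl ether, while the two ortho-OH groups stay free and decarboxylation supplies the base; no stereocentre is formed.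

Step 3
Reactants: 6 1-{2,6-dihydroxy-3-methyl-4-[(2-methylbut-3-en-2-yl)oxy]phenyl}ethan-1-one
Product: 7 (R)-2-acetyl-3,5-dihydroxy-4-methyl-4-(3-methylbut-2-en-1-yl)cyclohexa-2,5-dien-1-one
Conditions: Pd2(dba)3·CHCl3 (2.5 mol%), (R,R)-DACH-phenyl Trost ligand (7.5 mol%), degassed CH2Cl2 (0.05 M), −30 → 0 °C; NaHCO3 extraction, then acidify
Reagents that add atoms: none
Why: Proposed new method: Pd(0)–L* ionises the tertiary allylic C–O bond (the acylphloroglucinolate is a vinylogous-carboxylate leaving group) to a contact ion pair [(η3-prenyl)PdL*]+ ArO−, and the anion returns through carbon by outer-sphere attack on the unsubstituted allyl terminus, a formal enantioselective dearomative 1,3 O→C prenyl shift; the methyl-bearing ortho carbon is the enolate-type site that is alkylated in gem-dialkylations to filicinic acids and the only one that gives a stabilised vinylogous acid, its face is chosen by the chiral ligand pocket (this sets the quaternary stereocentre), and base-free 1:1 internal stoichiometry rules out a second prenylation; closest known reaction types are Pd-catalysed O→C allyl migration of allyl aryl and enol ethers, Pd/Trost-ligand asymmetric allylic dearomatisation of naphthols, and linear-selective asymmetric Pd prenylation of 3-substituted oxindoles.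

Step 4
Reactants: 7 (R)-2-acetyl-3,5-dihydroxy-4-methyl-4-(3-methylbut-2-en-1-yl)cyclohexa-2,5-dien-1-one; 3 1-[2,4,6-trihydroxy-3-(3-methylbut-2-en-1-yl)phenyl]ethan-1-one; 8 formaldehyde
Product: 11 (R)-2-acetyl-6-{[3-acetyl-2,4,6-trihydroxy-5-(3-methylbut-2-en-1-yl)phenyl]methyl}-3,5-dihydroxy-4-methyl-4-(3-methylbut-2-en-1-yl)cyclohexa-2,5-dien-1-one (target), via hydroxymethyl adduct 9 (not isolated), via methylene trione 10 (not isolated)
Conditions: 7 (1.0 equiv), 3 (2.0 equiv), 37% aq. HCHO (1.0 equiv, slow addition), KOH (3.0 equiv, 1% aq.)/MeOH, 0 °C → rt, 30 min; then 1 M HCl, 0 °C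
Reagents that add atoms: formaldehyde (8), C=O
Why: Classical base-mediated formaldehyde bridging of acylphloroglucinols, i.e. aldol addition of the enolate of 7 to CH2O, dehydration to the methylene trione and Michael addition of the only free ring carbon of the phenolate of 3; the quaternary stereocentre is not enolisable and is untouched.

**Compound list**
1 | 1-(2,4,6-trihydroxyphenyl)ethan-1-one | CC(=O)c1c(O)cc(O)cc1O | starting material
2 | 1-bromo-3-methylbut-2-ene | CC(C)=CCBr | starting material
3 | 1-[2,4,6-trihydroxy-3-(3-methylbut-2-en-1-yl)phenyl]ethan-1-one | CC(=O)c1c(O)cc(O)c(CC=C(C)C)c1O | intermediate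
4 | 1-(2,4,6-trihydroxy-3-methylphenyl)ethan-1-one | CC(=O)c1c(O)cc(O)c(C)c1O | starting material
5 | tert-butyl 2-methylbut-3-en-2-yl carbonate | CC(C)(C)OC(=O)OC(C)(C)C=C | starting material
6 | 1-{2,6-dihydroxy-3-methyl-4-[(2-methylbut-3-en-2-yl)oxy]phenyl}ethan-1-one | CC(=O)c1c(O)cc(OC(C)(C)C=C)c(C)c1O | intermediate
7 | (R)-2-acetyl-3,5-dihydroxy-4-methyl-4-(3-methylbut-2-en-1-yl)cyclohexa-2,5-dien-1-one | CC(=O)C1=C(O)[C@](C)(CC=C(C)C)C(O)=CC1=O | intermediate
8 | formaldehyde | C=O | starting material
9 | (R)-2-acetyl-3,5-dihydroxy-6-(hydroxymethyl)-4-methyl-4-(3-methylbut-2-en-1-yl)cyclohexa-2,5-dien-1-one | CC(=O)C1=C(O)[C@](C)(CC=C(C)C)C(O)=C(CO)C1=O | intermediate (not isolated)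
10 | (S)-2-acetyl-3-hydroxy-4-methyl-6-methylidene-4-(3-methylbut-2-en-1-yl)cyclohex-2-ene-1,5-dione (same spatial arrangement as 7; the descriptor changes because C5 is now a ketone) | CC(=O)C1=C(O)[C@](C)(CC=C(C)C)C(=O)C(=C)C1=O | intermediate (not isolated)
11 | (R)-2-acetyl-6-{[3-acetyl-2,4,6-trihydroxy-5-(3-methylbut-2-en-1-yl)phenyl]methyl}-3,5-dihydroxy-4-methyl-4-(3-methylbut-2-en-1-yl)cyclohexa-2,5-dien-1-one | CC(=O)C1=C(O)[C@](C)(CC=C(C)C)C(O)=C(Cc2c(O)c(CC=C(C)C)c(O)c(C(C)=O)c2O)C1=O | target

**Step count and risks**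

Total steps: 4. Longest linear sequence: 3 (4 → 6 → 7 → 11).

Three steps most likely to fail:

Step 3 (the proposed new step). The risks are:
- C-attack at the free C–H ring carbon instead of the methyl-bearing one, giving the aromatic 3-methyl-5-prenyl isomer. This isomer stays in the organic phase on NaHCO3 extraction, because 7 is far more acidic.
- O-return to the primary prenyl ether.
- Pd-mediated retro-allylation of 7 on long reaction times.
- Modest ee or the opposite sense of induction; the antipodal ligand is used if the first run gives the (S)-product.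

Fallback with known chemistry, setting out from 3 and coming back at 7: C-methylation of 3 with MeI/NaOMe in MeOH at 0 °C, which goes to the already alkylated ring carbon as in filicinic acid syntheses, gives racemic 2-acetyl-3,5-dihydroxy-4-methyl-4-(3-methylbut-2-en-1-yl)cyclohexa-2,5-dien-1-one F1. Preparative chiral SFC (amylose phase, CO2/MeOH with 0.1% formic acid) separates it into 7 and (S)-2-acetyl-3,5-dihydroxy-4-methyl-4-(3-methylbut-2-en-1-yl)cyclohexa-2,5-dien-1-one F2, which is set aside.

Step 4. The formaldehyde coupling is statistical, so the homo-dimers of 7 and of 3 compete with the cross-dimer; the excess of 3 only shifts the ratio. Fallback setting out from 3 and 7 and coming back at 11: a Mannich reaction of 3 with dimethylamine and formaldehyde (EtOH, rt) gives 1-{3-[(dimethylamino)methyl]-2,4,6-trihydroxy-5-(3-methylbut-2-en-1-yl)phenyl}ethan-1-one F3. Heated with 7 (1 equiv) in dioxane at 90 °C, it loses dimethylamine to give the ortho-quinone methide 4-acetyl-3,5-dihydroxy-6-methylidene-2-(3-methylbut-2-en-1-yl)cyclohexa-2,4-dien-1-one F4. This is trapped at the free enol carbon C6 of 7 to give 11, and no homo-dimer of 7 can form.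

Step 2. The same π-prenyl–Pd species can C-prenylate the electron-rich ring or etherify a second OH, and ether 6 is itself labile to Pd(0), so the reaction must be stopped cold. Fallback setting out from 4 and coming back at 6: Cu-catalysed propargylic etherification of 4 with 3-chloro-3-methylbut-1-yne (CuCl2·2H2O cat., DBU, MeCN, 0 °C) gives 1-{2,6-dihydroxy-3-methyl-4-[(2-methylbut-3-yn-2-yl)oxy]phenyl}ethan-1-one F5. Lindlar semi-hydrogenation (H2 1 atm, Pd/CaCO3–Pb, quinoline, EtOAc, rt) then gives 6.

**Further compounds**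
F1 | step 3 | racemic 2-acetyl-3,5-dihydroxy-4-methyl-4-(3-methylbut-2-en-1-yl)cyclohexa-2,5-dien-1-one | CC(=O)C1=C(O)C(C)(CC=C(C)C)C(O)=CC1=O
F2 | step 3 | (S)-2-acetyl-3,5-dihydroxy-4-methyl-4-(3-methylbut-2-en-1-yl)cyclohexa-2,5-dien-1-one | CC(=O)C1=C(O)[C@@](C)(CC=C(C)C)C(O)=CC1=O
F3 | step 4 | 1-{3-[(dimethylamino)methyl]-2,4,6-trihydroxy-5-(3-methylbut-2-en-1-yl)phenyl}ethan-1-one | CC(=O)c1c(O)c(CN(C)C)c(O)c(CC=C(C)C)c1O
F4 | step 4 | 4-acetyl-3,5-dihydroxy-6-methylidene-2-(3-methylbut-2-en-1-yl)cyclohexa-2,4-dien-1-one | C=C1C(=O)C(CC=C(C)C)=C(O)C(C(C)=O)=C1O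
F5 | step 2 | 1-{2,6-dihydroxy-3-methyl-4-[(2-methylbut-3-yn-2-yl)oxy]phenyl}ethan-1-one | CC(=O)c1c(O)cc(OC(C)(C)C#C)c(C)c1O
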